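## Retrosynthetic overview

1. Target 19 ⇐ C5'‑O‑acetylation and phenol desilylation of diol 17 ⇐ Zr‑catalysed carboalumination of alkyne 11 and Pd‑catalysed coupling with benzyl bromide 15 (builds the 2'E olefin and the aryl–C1' bond).
2. 11 ⇐ cis‑selective ketone reduction (C14') and catalytic asymmetric propargylation (C5') of keto‑enal 8.
3. 8 ⇐ ring‑forming C12'–O bond: enantioselective 5‑endo cycloetherification of the α'‑hydroxy dienone 7 (new method).
4. 7 ⇐ Claisen–Schmidt condensation of 8‑oxogeranyl acetate 2 (SeO2 on geranyl acetate 1) with 3‑hydroxy‑3‑methylbutan‑2‑one 3, then MnO2.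
5. 15 ⇐ 4‑methoxy‑2‑methylphenol 12 by ortho‑hydroxymethylation, silylation and bromination. Only the oxolane ring is built (step 4); the benzene ring is bought.

Assumption: side‑chain locants C1'–C16' count outwards from the benzylic carbon (C12' = oxolane CH–O, C14' = oxolane CH–OH); the catalyst enantiomer in step 4 is chosen so that 12'S is formed, the catalyst antipode in step 5 is written as that expected to give 5'R, and the sense of the new step 4 must be confirmed by experiment.

## Route

Step 1
Reactants: 1 geranyl acetate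
Product: 2 (2E,6E)-3,7-dimethyl-8-oxoocta-2,6-dien-1-yl acetate (8‑oxogeranyl acetate)
Conditions: SeO2 (1.2 equiv), 1,4‑dioxane/EtOH, 80 °C
Reagents that add atoms: selenium dioxide, O=[Se]=O
Why: Riley allylic oxidation (ene reaction then 2,3‑sigmatropic shift) attacks the (E)‑methyl of the most electron‑rich terminal olefin and gives the (E)‑enal in the usual moderate yield; no stereocentre is formed.

Step 2
Reactants: 2 8‑oxogeranyl acetate; 3 3‑hydroxy‑3‑methylbutan‑2‑one
Product: 6 (4E,6E,10E)-2,12-dihydroxy-2,6,10-trimethyldodeca-4,6,10-trien-3-one (dienone diol), via hydroxy enal 4 (not isolated), via aldol adduct 5 (not isolated)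
Conditions: 3 (3 equiv), LiOH·H2O (2.2 equiv), MeOH/H2O 3:1, 0 °C → rt
Reagents that add atoms: none
Why: Claisen–Schmidt aldol condensation, in which only the methyl group of 3 can enolise and E1cB dehydration gives the (E)‑enone (as in the citral/acetone condensation), with saponification of the primary acetate in the same pot.

Step 3
Reactants: 6 dienone diol
Product: 7 (2E,6E,8E)-11-hydroxy-3,7,11-trimethyl-10-oxododeca-2,6,8-trienal (keto‑enal)
Conditions: activated MnO2 (15 equiv), CH2Cl2, rt
Reagents that add atoms: none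
Why: chemoselective MnO2 oxidation of the primary allylic alcohol leaves the tertiary alcohol untouched and gives a substrate with no acid‑labile allylic C–O bond and no nucleophilic olefin for the next step.

Step 4
Reactants: 7 keto‑enal
Product: 8 (2E,6E)-7-[(2S)-5,5-dimethyl-4-oxooxolan-2-yl]-3-methylocta-2,6-dienal
Conditions: BINOL N‑triflylphosphoramide with 3,3'‑bis(2,4,6‑triisopropylphenyl) groups (5 mol %, the enantiomer that delivers 12'S), 5 Å MS, toluene, −30 → −10 °C; Et3N quench
Reagents that add atoms: none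
Why: Proposed new method: enantioselective Brønsted‑acid‑catalysed 5‑endo cycloetherification of an α'‑hydroxy dienone, in which the chiral N‑triflylphosphoramide protonates the ketone to a hydroxy‑pentadienyl cation held as a contact ion pair, so that ring closure is the allowed capture of an allyl cation by the tertiary hydroxyl (its proton passing to the basic site of the anion) and the aryl walls of the anion expose one face of C12', forming the oxolane C12'–O bond and setting 12'S under kinetic control at low temperature; the closest known reaction types are the racemic sulfonic‑acid‑mediated 5‑endo cyclisation of α'‑hydroxy enones to dihydrofuran‑3(2H)‑ones and chiral N‑triflylphosphoramide catalysis of cationic dienone cyclisations (asymmetric Nazarov) and of intramolecular oxa‑Michael additions.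

Step 5
Reactants: 8 oxolanone enal; 9 allenylboronic acid pinacol ester
Product: 10 (5S)-5-[(2E,6E,8R)-8-hydroxy-6-methylundeca-2,6-dien-10-yn-2-yl]-2,2-dimethyloxolan-3-one
Conditions: 9 (1.5 equiv), (R)‑TRIP phosphoric acid (5 mol %), 4 Å MS, toluene, −20 → 0 °C
Reagents that add atoms: none
Why: chiral phosphoric acid‑catalysed propargylation with an allenylboronate (SE2' through a closed six‑membered transition state) is selective for the aldehyde over the hindered α‑quaternary ketone and sets C5' as R under catalyst control.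

Step 6
Reactants: 10 keto alkynol
Product: 11 (3S,5S)-5-[(2E,6E,8R)-8-hydroxy-6-methylundeca-2,6-dien-10-yn-2-yl]-2,2-dimethyloxolan-3-ol
Conditions: LiBH(s‑Bu)3 (2.3 equiv), THF, −78 °C; H2O
Reagents that add atoms: none
Why: substrate‑controlled reduction with a bulky trialkylborohydride delivers hydride to the ring face anti to the C12' alkenyl group, giving the 12',14'‑cis alcohol (14'S); any trans epimer is removed by chromatography.

Step 7
Reactants: 12 4‑methoxy‑2‑methylphenol
Product: 13 2-(hydroxymethyl)-4-methoxy-6-methylphenol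
Conditions: 37% aq. CH2O (1.5 equiv), NaOH (1.0 equiv), H2O, rt; AcOH
Reagents that add atoms: formaldehyde, C=O
Why: Lederer–Manasse hydroxymethylation of the phenoxide can occur only at the single free ortho position, because the para position carries OMe and the other ortho position carries Me.

Step 8
Reactants: 13 hydroxymethyl phenol
Product: 14 tert-butyl{[2-(tert-butyldimethylsilyloxy)-5-methoxy-3-methylphenyl]methoxy}dimethylsilane (bis‑silyl ether)
Conditions: TBSCl (2.4 equiv), imidazole (5 equiv), DMF, rt → 40 °C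
Reagents that add atoms: tert‑butyldimethylsilyl chloride, CC(C)(C)[Si](C)(C)Cl
Why: standard silylation of both hydroxyls protects the phenol for the later organometallic step.

Step 9
Reactants: 14 bis‑silyl ether
Product: 15 [2-(bromomethyl)-4-methoxy-6-methylphenoxy](tert-butyl)dimethylsilane
Conditions: Ph3PBr2 (1.1 equiv), CH2Cl2, 0 °C → rt
Reagents that add atoms: dibromotriphenylphosphorane, BrP(Br)(c1ccccc1)(c1ccccc1)c1ccccc1
Why: direct conversion of the benzylic silyl ether into the bromide (oxyphosphonium formation then SN2 by bromide), while the aryl silyl ether cannot be displaced and stays.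

Step 10
Reactants: 11 diol alkyne; 15 silyloxybenzyl bromide
Product: 17 (3S,5S)-5-[(2E,6E,8R,10E)-12-{2-[tert-butyl(dimethyl)silyl]oxy-5-methoxy-3-methylphenyl}-8-hydroxy-6,10-dimethyldodeca-2,6,10-trien-2-yl]-2,2-dimethyloxolan-3-ol, via alkenylalane 16 (not isolated)
Conditions: Me3Al (4.5 equiv), Cp2ZrCl2 (0.3 equiv), H2O (1 equiv), CH2Cl2, −20 → 0 °C; then 15 (1.2 equiv), Pd(PPh3)4 (5 mol %), THF, rt; aq. potassium sodium tartrate
Reagents that add atoms: trimethylaluminium, C[Al](C)C
Why: Negishi zirconium‑catalysed syn‑carboalumination places methyl on the internal and aluminium on the terminal alkyne carbon (the hydroxyls ride as aluminium alkoxides), and the alkenyl–benzyl cross‑coupling at zerovalent palladium proceeds with retention, so the C2'=C3' olefin is formed as E only.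

Step 11
Reactants: 17 silyl ether diol
Product: 19 CNP0148147.2, (2E,5R,6E,10E)-1-(2-hydroxy-5-methoxy-3-methylphenyl)-11-[(2S,4S)-4-hydroxy-5,5-dimethyloxolan-2-yl]-3,7-dimethyldodeca-2,6,10-trien-5-yl acetate, via acetate silyl ether 18 (not isolated)
Conditions: Ac2O (1.3 equiv), pyridine, CH2Cl2, 0 °C; MeOH, evaporate; then Bu4NF/AcOH (1.2 equiv each), THF, 0 °C
Reagents that add atoms: acetic anhydride, CC(=O)OC(C)=O
Why: acylation without DMAP takes the open allylic C5' hydroxyl (retention) in preference to the neopentyl‑type C14' hydroxyl next to the ring CMe2, and buffered fluoride then cleaves only the aryl silyl ether, leaving the secondary acetate.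

## Compound list

1 | geranyl acetate | CC(=O)OC/C=C(\C)CCC=C(C)C | starting material
2 | (2E,6E)-3,7-dimethyl-8-oxoocta-2,6-dien-1-yl acetate | CC(=O)OC/C=C(\C)CC/C=C(\C)C=O | intermediate
3 | 3-hydroxy-3-methylbutan-2-one | CC(=O)C(C)(C)O | starting material
4 | (2E,6E)-8-hydroxy-2,6-dimethylocta-2,6-dienal | OC/C=C(\C)CC/C=C(\C)C=O | intermediate
5 | (6E,10E)-2,5,12-trihydroxy-2,6,10-trimethyldodeca-6,10-dien-3-one (racemic at C5) | OC/C=C(\C)CC/C=C(\C)C(O)CC(=O)C(C)(C)O | intermediate
6 | (4E,6E,10E)-2,12-dihydroxy-2,6,10-trimethyldodeca-4,6,10-trien-3-one | OC/C=C(\C)CC/C=C(\C)/C=C/C(=O)C(C)(C)O | intermediate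
7 | (2E,6E,8E)-11-hydroxy-3,7,11-trimethyl-10-oxododeca-2,6,8-trienal | O=C/C=C(\C)CC/C=C(\C)/C=C/C(=O)C(C)(C)O | intermediate
8 | (2E,6E)-7-[(2S)-5,5-dimethyl-4-oxooxolan-2-yl]-3-methylocta-2,6-dienal | O=C/C=C(\C)CC/C=C(\C)[C@@H]1CC(=O)C(C)(C)O1 | intermediate
9 | allenylboronic acid pinacol ester | C=C=CB1OC(C)(C)C(C)(C)O1 | starting material
10 | (5S)-5-[(2E,6E,8R)-8-hydroxy-6-methylundeca-2,6-dien-10-yn-2-yl]-2,2-dimethyloxolan-3-one | C#CC[C@H](/C=C(\C)CC/C=C(\C)[C@@H]1CC(=O)C(C)(C)O1)O | intermediate
11 | (3S,5S)-5-[(2E,6E,8R)-8-hydroxy-6-methylundeca-2,6-dien-10-yn-2-yl]-2,2-dimethyloxolan-3-ol | C#CC[C@H](/C=C(\C)CC/C=C(\C)[C@@H]1C[C@H](O)C(C)(C)O1)O | intermediate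
12 | 4-methoxy-2-methylphenol | COc1ccc(O)c(C)c1 | starting material
13 | 2-(hydroxymethyl)-4-methoxy-6-methylphenol | COc1cc(C)c(O)c(CO)c1 | intermediate
14 | bis(tert-butyldimethylsilyl) ether of 13 | COc1cc(C)c(O[Si](C)(C)C(C)(C)C)c(CO[Si](C)(C)C(C)(C)C)c1 | intermediate
15 | [2-(bromomethyl)-4-methoxy-6-methylphenoxy](tert-butyl)dimethylsilane | COc1cc(C)c(O[Si](C)(C)C(C)(C)C)c(CBr)c1 | intermediate
16 | (E)-alkenyl(dimethyl)alane from 11, both hydroxyls as dimethylaluminium alkoxides | C[Al](C)/C=C(\C)C[C@H](/C=C(\C)CC/C=C(\C)[C@@H]1C[C@H](O[Al](C)C)C(C)(C)O1)O[Al](C)C | intermediate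
17 | (3S,5S)-5-[(2E,6E,8R,10E)-12-{2-[tert-butyl(dimethyl)silyl]oxy-5-methoxy-3-methylphenyl}-8-hydroxy-6,10-dimethyldodeca-2,6,10-trien-2-yl]-2,2-dimethyloxolan-3-ol | COc1cc(C)c(O[Si](C)(C)C(C)(C)C)c(C/C=C(\C)C[C@H](/C=C(\C)CC/C=C(\C)[C@@H]2C[C@H](O)C(C)(C)O2)O)c1 | intermediate
18 | C5' acetate of 17 (aryl silyl ether retained) | COc1cc(C)c(O[Si](C)(C)C(C)(C)C)c(C/C=C(\C)C[C@H](/C=C(\C)CC/C=C(\C)[C@@H]2C[C@H](O)C(C)(C)O2)OC(C)=O)c1 | intermediate
19 | CNP0148147.2, (2E,5R,6E,10E)-1-(2-hydroxy-5-methoxy-3-methylphenyl)-11-[(2S,4S)-4-hydroxy-5,5-dimethyloxolan-2-yl]-3,7-dimethyldodeca-2,6,10-trien-5-yl acetate | COc1cc(C)c(O)c(C/C=C(\C)C[C@H](/C=C(\C)CC/C=C(\C)[C@@H]2C[C@H](O)C(C)(C)O2)OC(C)=O)c1 | target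

## Count and risks

Total step count: 11. Longest linear sequence: 8 steps (steps 1–6, 10, 11); steps 7–9 make the aryl partner.

Step 4 (the proposed new cyclisation; risks are low enantioselectivity and erosion by reversible ring opening). The fallback sets out from 7 and uses known chemistry only. Compound 7 is closed with TsOH·H2O (10 mol %) in 1,2‑dichloroethane at 50 °C, the established racemic acid‑mediated 5‑endo cyclisation of α'‑hydroxy enones, to give the racemic oxolanone enal F1. Propargylation exactly as in step 5 then gives 10 together with its C12' epimer F2. A catalyst‑controlled Corey–Bakshi–Shibata reduction ((R)‑2‑methyl‑CBS‑oxazaborolidine, BH3·SMe2, THF, −20 °C) fixes C14' as S in both, so the pair becomes the cis diol 11 and the trans diol F3. These are separated on silica (at most half of the material is useful), and the route is rejoined at 11.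

Step 10 (one‑pot carboalumination and coupling; the chelated alkoxy‑alane may transmetalate sluggishly, and the allylic oxolane ether sees Lewis acid). The fallback sets out from 11 and reverses the polarity of the coupling. Alane 16 is made as before but quenched with I2 (THF, −30 °C) to give the isolable (E)‑alkenyl iodide F4. Bromide 15 is converted separately into the benzylzinc bromide F5 (Zn dust, LiCl, THF, rt). Negishi coupling of F4 with F5 (1.5 equiv) under Pd(OAc)2/SPhos in THF at rt, conditions that tolerate free hydroxyls, returns to the route at 17.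

Step 11 (chemoselective acetylation of C5'‑OH beside C14'‑OH). The fallback sets out from 8 and replaces steric discrimination by mechanism‑based selection. Propargylation with (S)‑TRIP phosphoric acid gives the 5'S alkynol F6, LiBH(s‑Bu)3 reduction gives the 5'S diol F7, and carboalumination/coupling with 15 as in step 10 (through the epimeric alkenylalane F8) gives the 5'S silyl ether diol F9. Mitsunobu esterification (AcOH, PPh3, DIAD, toluene, 0 °C) can displace only the C5' oxyphosphonium (SN2 at the neopentyl C14' is not possible) and inverts it to the 5'R acetate, rejoining the route at 18, which is desilylated as in step 11.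

Further compounds
F1 | step 4 | racemic (2E,6E)-7-(5,5-dimethyl-4-oxooxolan-2-yl)-3-methylocta-2,6-dienal | O=C/C=C(\C)CC/C=C(\C)C1CC(=O)C(C)(C)O1
F2 | step 4 | (5R)-5-[(2E,6E,8R)-8-hydroxy-6-methylundeca-2,6-dien-10-yn-2-yl]-2,2-dimethyloxolan-3-one (C12' epimer of 10) | C#CC[C@H](/C=C(\C)CC/C=C(\C)[C@H]1CC(=O)C(C)(C)O1)O
F3 | step 4 | (3S,5R)-5-[(2E,6E,8R)-8-hydroxy-6-methylundeca-2,6-dien-10-yn-2-yl]-2,2-dimethyloxolan-3-ol (trans diol) | C#CC[C@H](/C=C(\C)CC/C=C(\C)[C@H]1C[C@H](O)C(C)(C)O1)O
F4 | step 10 | (3S,5S)-5-[(2E,6E,8R,10E)-8-hydroxy-11-iodo-6,10-dimethylundeca-2,6,10-trien-2-yl]-2,2-dimethyloxolan-3-ol | I/C=C(\C)C[C@H](/C=C(\C)CC/C=C(\C)[C@@H]1C[C@H](O)C(C)(C)O1)O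
F5 | step 10 | {2-[tert-butyl(dimethyl)silyl]oxy-5-methoxy-3-methylbenzyl}zinc bromide | COc1cc(C)c(O[Si](C)(C)C(C)(C)C)c(C[Zn]Br)c1
F6 | step 11 | (5S)-5-[(2E,6E,8S)-8-hydroxy-6-methylundeca-2,6-dien-10-yn-2-yl]-2,2-dimethyloxolan-3-one (C5' epimer of 10) | C#CC[C@@H](/C=C(\C)CC/C=C(\C)[C@@H]1CC(=O)C(C)(C)O1)O
F7 | step 11 | (3S,5S)-5-[(2E,6E,8S)-8-hydroxy-6-methylundeca-2,6-dien-10-yn-2-yl]-2,2-dimethyloxolan-3-ol (C5' epimer of 11) | C#CC[C@@H](/C=C(\C)CC/C=C(\C)[C@@H]1C[C@H](O)C(C)(C)O1)O
F8 | step 11 | (E)-alkenyl(dimethyl)alane from F7, both hydroxyls as dimethylaluminium alkoxides | C[Al](C)/C=C(\C)C[C@@H](/C=C(\C)CC/C=C(\C)[C@@H]1C[C@H](O[Al](C)C)C(C)(C)O1)O[Al](C)C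
F9 | step 11 | C5' epimer (8S) of 17 | COc1cc(C)c(O[Si](C)(C)C(C)(C)C)c(C/C=C(\C)C[C@@H](/C=C(\C)CC/C=C(\C)[C@@H]2C[C@H](O)C(C)(C)O2)O)c1
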